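**Retrosynthetic overview**
1. Target 20 comes from triacetate 19, and 19 from the 7β-alcohol 18 by Mitsunobu inversion at C7. Alcohol 18 comes from enone 17, whose C9–C11 bond is made by a B-alkyl Suzuki coupling of chloro enone 13 with dienol 15.
2. Key disconnection C9–C10: the exocyclic alkene of 12 adds to its own dichlorovinyl ketone by a hydrogen-atom-transfer radical 6-endo addition–elimination. This closes ring B and sets the quaternary C10.
3. C5–C6 comes from a catalytic asymmetric anti-allylboration of keto aldehyde 9 (from acetyl chloride and 1,1-dichloropropene) with allylboronate 4. This sets C5 and C6.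
4. Ring order: ring A comes with 3-methylcyclohexenone (gem-dimethyl by cuprate addition). Ring B is closed second, in the radical step.

Assumption: positions follow labdane numbering (ring A = C1–C5 and C10, ring B = C5–C10), and the target is read as (5S,6S,7S,10S), i.e. 6β,7α-diacetoxylabda-8,13E-dien-15-ol with a trans-decalin.

**Step 1**
Reactants: 1 3-methylcyclohex-2-en-1-one
Product: 3 3,3-dimethylcyclohex-1-en-1-yl trifluoromethanesulfonate, via lithium enolate 2 (not isolated)
Conditions: Me2CuLi, Et2O, 0 °C; then PhNTf2, THF, 0 °C to rt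
Reagents that add atoms: lithium dimethylcuprate [Li+].C[Cu-]C; N-phenylbis(trifluoromethanesulfonimide) O=S(=O)(N(c1ccccc1)S(=O)(=O)C(F)(F)F)C(F)(F)F
Why: Cuprate conjugate addition builds the C4 gem-dimethyl group, and O-triflation of the regiodefined enolate fixes the double bond between C10 and C5; no stereocentre is formed.

**Step 2**
Reactants: 3 3,3-dimethylcyclohex-1-en-1-yl trifluoromethanesulfonate
Product: 4 2-[(3,3-dimethylcyclohex-1-en-1-yl)methyl]-4,4,5,5-tetramethyl-1,3,2-dioxaborolane
Conditions: CH2(Bpin)2, Pd(dppf)Cl2 (5 mol %), aq. KOH, 1,4-dioxane, rt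
Reagents that add atoms: bis(pinacolatoboryl)methane CC1(C)OB(CB2OC(C)(C)C(C)(C)O2)OC1(C)C
Why: In this Suzuki–Miyaura coupling of a geminal diboronate, hydroxide activates one boron, zerovalent palladium inserts into the C–OTf bond and CH2Bpin (future C20) is transferred, giving an allylboronate with C4 locked trans to CH2B; no stereocentre is formed.

**Step 3**
Reactants: 5 acetyl chloride; 6 1,1-dichloroprop-1-ene
Product: 8 4,4-dichloro-3-methylbut-3-en-2-one, via trichloro ketone 7 (not isolated)
Conditions: AlCl3 (1.1 equiv), CH2Cl2, 0 °C to rt; then Et3N, 0 °C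
Reagents that add atoms: none
Why: In this Friedel–Crafts-type (Kondakov) acylation the acylium ion attacks the CH carbon because the resulting cation is stabilised by two chlorines and captures chloride, and Et3N then removes HCl by E1cB elimination; no stereocentre remains.

**Step 4**
Reactants: 8 4,4-dichloro-3-methylbut-3-en-2-one
Product: 9 4,4-dichloro-3-methyl-2-oxobut-3-enal
Conditions: SeO2, 1,4-dioxane/H2O, 90 °C; distilled and dried azeotropically before use
Reagents that add atoms: selenium dioxide O=[Se]=O
Why: Riley oxidation converts the enolisable acetyl CH3 into the aldehyde, while the vinylic methyl on the electron-poor alkene reacts much more slowly; no stereocentre is formed.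

**Step 5**
Reactants: 4 allylboronate; 9 4,4-dichloro-3-methyl-2-oxobut-3-enal
Product: 11 (1S)-4,4-dichloro-1-[(1S)-2,2-dimethyl-6-methylidenecyclohexyl]-1-hydroxy-3-methylbut-3-en-2-one (5S,6S anti adduct), via pinacol borate 10 (not isolated)
Conditions: (S)-TRIP [(S)-3,3'-bis(2,4,6-triisopropylphenyl)-1,1'-binaphthyl-2,2'-diyl hydrogen phosphate] (10 mol %), 4 Å MS, toluene, −78 to −40 °C; aq. NaHCO3 work-up
Reagents that add atoms: none
Why: This phosphoric-acid-catalysed allylboration runs through a Zimmerman–Traxler chair, so the E-type γ-substituent C4 sits equatorial and gives only the anti adduct (the 5α-H/6β-O relationship of the target), the catalyst selects the si face of the aldehyde (6S, hence 5S), and the aldehyde reacts far faster than the ketone.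

**Step 6**
Reactants: 11 anti hydroxy ketone
Product: 12 (1S)-4,4-dichloro-1-[(1S)-2,2-dimethyl-6-methylidenecyclohexyl]-3-methyl-2-oxobut-3-en-1-yl acetate
Conditions: Ac2O, pyridine, DMAP (cat.), CH2Cl2, 0 °C
Reagents that add atoms: acetic anhydride CC(=O)OC(C)=O
Why: This O-acylation installs the final C6 acetate early and stops the free hydroxyl from closing onto the chlorovinyl ketone to give a furanone; C5 and C6 are untouched.

**Step 7 (key step)**
Reactants: 12 dichlorovinyl ketone acetate
Product: 13 (1S,4aS,8aS)-4-chloro-3,4a,8,8-tetramethyl-2-oxo-1,2,4a,5,6,7,8,8a-octahydronaphthalen-1-yl acetate (trans-decalin with 6β-OAc)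
Conditions: Fe(acac)3 (20 mol %), PhSiH3 (2 equiv), Na2HPO4 (2 equiv), i-PrOH/THF (0.02 M), 50 °C
Reagents that add atoms: none
Why: Proposed new method: the iron hydride formed from Fe(acac)3 and PhSiH3 transfers a hydrogen atom to the CH2 of the 1,1-disubstituted alkene, and the nucleophilic tertiary C10 radical (a 4-oxo-5-hexenyl radical) adds 6-endo to the electron-poor CCl2 carbon, because attack at the α-carbon is polarity-mismatched and would place two quaternary carbons next to each other in a five-membered ring; divalent iron then reduces the α-keto radical and the enolate expels chloride, which restores the enone; the C5 chain stays equatorial and the new bond forms equatorially in a chair-like transition state, with the small C6 oxygen rather than C7 in the crowded slot between C4 and C10, so C20 becomes axial and the trans-decalin (10S) results; the closest known reaction types are the iron-catalysed reductive olefin coupling (hydrogen-atom-transfer Giese cyclisation) and hydrogen-atom-transfer addition–elimination on β-nitrostyrenes.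

**Step 8**
Reactants: 14 (2E)-3-methylpent-2-en-4-yn-1-ol
Product: 15 (2E)-3-methylpenta-2,4-dien-1-ol
Conditions: H2 (1 atm), Pd/CaCO3 poisoned with Pb(OAc)2, quinoline, EtOAc, rt
Reagents that add atoms: none
Why: Semihydrogenation of the terminal alkyne on poisoned palladium stops at the diene and keeps the E-trisubstituted alkene.

**Step 9**
Reactants: 15 (2E)-3-methylpenta-2,4-dien-1-ol; 13 chloro enone
Product: 17 (1S,4aS,8aS)-4-[(3E)-5-hydroxy-3-methylpent-3-en-1-yl]-3,4a,8,8-tetramethyl-2-oxo-1,2,4a,5,6,7,8,8a-octahydronaphthalen-1-yl acetate, via alkylborane 16 (not isolated)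
Conditions: 9-BBN-H (2.2 equiv), THF, 0 °C to rt; then 13, Pd(OAc)2 (5 mol %), SPhos (10 mol %), aq. K3PO4, THF, 40 °C
Reagents that add atoms: none
Why: In this hydroboration/B-alkyl Suzuki–Miyaura sequence 9-BBN-H first caps the OH and then adds anti-Markovnikov to the monosubstituted vinyl group only, zerovalent palladium inserts into the activated (vinylogous acyl chloride) C9–Cl bond, and C6 holds because its equatorial hydrogen is poorly aligned for enolisation.

**Step 10**
Reactants: 17 acetoxy enone
Product: 18 (1S,2R,4aS,8aS)-2-hydroxy-4-[(3E)-5-hydroxy-3-methylpent-3-en-1-yl]-3,4a,8,8-tetramethyl-1,2,4a,5,6,7,8,8a-octahydronaphthalen-1-yl acetate (6β-OAc 7β-OH)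
Conditions: NaBH4, CeCl3·7H2O, MeOH, −78 °C; AcOH quench
Reagents that add atoms: none
Why: In this Luche 1,2-reduction hydride arrives from the open α face, opposite the axial C20 methyl and the 6β-acetate, giving the 7β-alcohol (7R), and the cold acidic quench prevents acetyl migration.

**Step 11**
Reactants: 18 7β-alcohol
Product: 19 (1S,2S,4aS,8aS)-4-[(3E)-5-acetoxy-3-methylpent-3-en-1-yl]-3,4a,8,8-tetramethyl-1,2,4a,5,6,7,8,8a-octahydronaphthalene-1,2-diyl diacetate
Conditions: AcOH (3 equiv), PPh3 (3 equiv), DIAD (3 equiv), toluene, 0 °C to rt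
Reagents that add atoms: acetic acid CC(=O)O
Why: In this Mitsunobu reaction acetate displaces the activated allylic 7β-oxygen from the open α face with inversion (7S), ionisation to the allyl cation or the 6β,7β-acetoxonium ion would be captured from the same face, attack at C9 is blocked, and the primary C15 alcohol is esterified at the same time.

**Step 12**
Reactants: 19 triacetate
Product: 20 (1S,2S,4aS,8aS)-4-[(3E)-5-hydroxy-3-methylpent-3-en-1-yl]-3,4a,8,8-tetramethyl-1,2,4a,5,6,7,8,8a-octahydronaphthalene-1,2-diyl diacetate (target)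
Conditions: K2CO3 (0.2 equiv), MeOH, 0 °C, stopped at full conversion of 19
Reagents that add atoms: none
Why: In this chemoselective base-catalysed transesterification the unhindered primary allylic acetate is methanolysed much faster than the axial 6β-acetate and the flanked 7α-acetate; no stereocentre is touched.

**Compound list**
1 | 3-methylcyclohex-2-en-1-one | CC1=CC(=O)CCC1 | starting material
2 | lithium 3,3-dimethylcyclohex-1-en-1-olate | [Li+].[O-]C1=CC(C)(C)CCC1 | intermediate
3 | 3,3-dimethylcyclohex-1-en-1-yl trifluoromethanesulfonate | CC1(C)CCCC(OS(=O)(=O)C(F)(F)F)=C1 | intermediate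
4 | 2-[(3,3-dimethylcyclohex-1-en-1-yl)methyl]-4,4,5,5-tetramethyl-1,3,2-dioxaborolane | CC1(C)CCCC(CB2OC(C)(C)C(C)(C)O2)=C1 | intermediate
5 | acetyl chloride | CC(=O)Cl | starting material
6 | 1,1-dichloroprop-1-ene | CC=C(Cl)Cl | starting material
7 | 4,4,4-trichloro-3-methylbutan-2-one (racemic) | CC(=O)C(C)C(Cl)(Cl)Cl | intermediate
8 | 4,4-dichloro-3-methylbut-3-en-2-one | CC(=O)C(C)=C(Cl)Cl | intermediate
9 | 4,4-dichloro-3-methyl-2-oxobut-3-enal | O=CC(=O)C(C)=C(Cl)Cl | intermediate
10 | pinacol borate of 11 (5S,6S) | CC1(C)OB(O[C@H](C(=O)C(C)=C(Cl)Cl)[C@@H]2C(=C)CCCC2(C)C)OC1(C)C | intermediate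
11 | (1S)-4,4-dichloro-1-[(1S)-2,2-dimethyl-6-methylidenecyclohexyl]-1-hydroxy-3-methylbut-3-en-2-one | O[C@H](C(=O)C(C)=C(Cl)Cl)[C@@H]1C(=C)CCCC1(C)C | intermediate
12 | (1S)-4,4-dichloro-1-[(1S)-2,2-dimethyl-6-methylidenecyclohexyl]-3-methyl-2-oxobut-3-en-1-yl acetate | CC(=O)O[C@H](C(=O)C(C)=C(Cl)Cl)[C@@H]1C(=C)CCCC1(C)C | intermediate
13 | (1S,4aS,8aS)-4-chloro-3,4a,8,8-tetramethyl-2-oxo-1,2,4a,5,6,7,8,8a-octahydronaphthalen-1-yl acetate | CC(=O)O[C@@H]1C(=O)C(C)=C(Cl)[C@@]2(C)CCCC(C)(C)[C@H]12 | intermediate
14 | (2E)-3-methylpent-2-en-4-yn-1-ol | C#C/C(C)=C/CO | starting material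
15 | (2E)-3-methylpenta-2,4-dien-1-ol | C=C/C(C)=C/CO | intermediate
16 | 9-[(3E)-5-(9-borabicyclo[3.3.1]nonan-9-yloxy)-3-methylpent-3-en-1-yl]-9-borabicyclo[3.3.1]nonane | B1(CC/C(C)=C/COB2C3CCCC2CCC3)C4CCCC1CCC4 | intermediate
17 | (1S,4aS,8aS)-4-[(3E)-5-hydroxy-3-methylpent-3-en-1-yl]-3,4a,8,8-tetramethyl-2-oxo-1,2,4a,5,6,7,8,8a-octahydronaphthalen-1-yl acetate | CC(=O)O[C@@H]1C(=O)C(C)=C(CC/C(C)=C/CO)[C@@]2(C)CCCC(C)(C)[C@H]12 | intermediate
18 | (1S,2R,4aS,8aS)-2-hydroxy-4-[(3E)-5-hydroxy-3-methylpent-3-en-1-yl]-3,4a,8,8-tetramethyl-1,2,4a,5,6,7,8,8a-octahydronaphthalen-1-yl acetate | CC(=O)O[C@@H]1[C@H](O)C(C)=C(CC/C(C)=C/CO)[C@@]2(C)CCCC(C)(C)[C@H]12 | intermediate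
19 | (1S,2S,4aS,8aS)-4-[(3E)-5-acetoxy-3-methylpent-3-en-1-yl]-3,4a,8,8-tetramethyl-1,2,4a,5,6,7,8,8a-octahydronaphthalene-1,2-diyl diacetate | CC(=O)O[C@@H]1[C@@H](OC(C)=O)C(C)=C(CC/C(C)=C/COC(C)=O)[C@@]2(C)CCCC(C)(C)[C@H]12 | intermediate
20 | 6β,7α-diacetoxylabda-8,13E-dien-15-ol (5S,6S,7S,10S) | CC(=O)O[C@@H]1[C@@H](OC(C)=O)C(C)=C(CC/C(C)=C/CO)[C@@]2(C)CCCC(C)(C)[C@H]12 | target

**Step count**
Total: 12 steps. Longest linear sequence: 9 steps (1, 2, 5, 6, 7, 9, 10, 11, 12).

**Three steps most likely to fail**

Step 7. The dichlorovinyl ketone is an untested acceptor for this type of cyclisation. The bond joins a tertiary radical to a fully substituted carbon. Simple hydrogenation, hydrogen back-transfer to the C5=C10 alkene (which would erase C5), or closure to the cis-decalin could all compete.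
The fallback drops metal-hydride initiation and makes the same C10 radical by halogen abstraction. It sets out from 12. Markovnikov addition of HCl (AcCl/EtOH, CH2Cl2, −20 °C) gives the C10 tertiary chloride of 12 F1. Slow addition of (Me3Si)3SiH with Et3B/air in benzene then abstracts the tertiary chlorine. The radical closes onto the CCl2 carbon, and the chlorine atom it expels carries the chain by taking hydrogen from the silane. The fallback comes back to the route at 13.

Step 5. The keto aldehyde is very electrophilic, so the uncatalysed racemic allylboration may outrun the phosphoric acid pathway. Attack through neopentyl C5 is also slow, and 9 may be partly hydrated.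
The fallback accepts the background reaction and moves the source of chirality to an acylative kinetic resolution. It sets out from 4 and 9 without catalyst (toluene, rt). The chair transition state still gives only the anti adduct, now as a racemate: 10 forms together with the enantiomer of borate 10 F2, and work-up gives 11 together with the enantiomer of alcohol 11 F3. Acetylation with Ac2O and a chiral isothiourea acyl-transfer catalyst (HyperBTM, enantiomer chosen to acylate the 6S alcohol) is stopped near half conversion. F3 is left behind and removed by chromatography. The fallback comes back at 12, so it also replaces step 6.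

Step 9. The C9–Cl bond sits between the quaternary C10 and the methyl-bearing C8, so transmetallation and reductive elimination may be too slow. Long exposure to base would then endanger the α-acetoxy ketone.
The fallback changes the order of bond formation. It sets out from 12 and alkylborane 16. The unhindered dichlorovinyl ketone is mono-coupled under the same palladium conditions at rt to give the monochloro enone carrying the side chain F4 (E/Z mixture, which does not matter). The iron-hydride cyclisation of step 7 is then run on F4. The 1,1-disubstituted alkene accepts the hydrogen atom faster than the trisubstituted allylic-alcohol alkene, and loss of the remaining chloride gives the enone directly. The fallback comes back at 17.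

**Further compounds**
F1 | step 7 | C10 tertiary chloride of 12 (epimers at C10) | CC(=O)O[C@H](C(=O)C(C)=C(Cl)Cl)[C@@H]1C(C)(Cl)CCCC1(C)C
F2 | step 5 | enantiomer of borate 10 | CC1(C)OB(O[C@@H](C(=O)C(C)=C(Cl)Cl)[C@H]2C(=C)CCCC2(C)C)OC1(C)C
F3 | step 5 | enantiomer of alcohol 11 | O[C@@H](C(=O)C(C)=C(Cl)Cl)[C@H]1C(=C)CCCC1(C)C
F4 | step 9 | monochloro enone carrying the side chain (E/Z mixture at C8=C9) | CC(=O)O[C@H](C(=O)C(C)=C(Cl)CC/C(C)=C/CO)[C@@H]1C(=C)CCCC1(C)C
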